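- After 15.0 min the red run still held 78.4% of its starting material, and yet its last 5.00 min gained 7.5 percentage points, where its mean pace gives 7.2 points.

common to all: starting material 0.80 M

|  | reagent | free catalyst | remark |
|---|---|---|---|
| ochre | 1.7 equiv | 0.2 mol% | run made earlier |
| amber | 2.6 equiv | 0.2 mol% | run made earlier |
| red | 1.2 equiv | 0.4 mol% | run made earlier |
| flask | 1.20 equiv | 0.2 mol% |  |

- ochre (time / min: product / %): 2.00: 1.0; 6.00: 4.7; 10.0: 6.9; 15.0: 8.4
- amber (time / min: product / %): 1.33: 1.1; 3.00: 1.4; 6.00: 2.7; 15.0: 7.6
- red (time / min: product / %): 2.00: 3.0; 6.00: 7.8; 10.0: 14.1; 15.0: 21.6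

(readings scatter by 1 percentage point)

- the analysis behind the earlier runs scatters by 1 percentage point, standard deviation
- steps under discussion: catalyst intermediate C <-> catalyst intermediate D; reagent + catalyst intermediate B <-> idle complex; reagent + free catalyst -> catalyst intermediate A; catalyst intermediate D -> free catalyst + product; catalyst intermediate A -> by-product + catalyst intermediate B; starting material + catalyst intermediate B -> catalyst intermediate C

* factor on the rate of making product when 10% of the starting material are converted if free catalyst is charged twice over
* factor on the rate when 10% of the starting material are converted if free catalyst is charged at 1 mol% instead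

- So I replaced the red curve by its mean and defined T, the mean turnover frequency, as the product made per catalyst charged per minute: 3.60 min⁻¹. One reading's scatter puts 4.63% on it.
- I then turned the question round: the factors could leave 2 and 5.00 if T changed with the charge, for instance if the catalyst took a real bite out of the reagent.
- For a flask at 1 mol%, counting one reagent held on every catalyst, I reckoned the bite as 0.833% of the reagent charge.
- The readings give a yardstick at one loading. From the ochre run to the amber run, both at 0.2 mol%, the reagent rose by 52.9%, and the same mean figure went from 2.80 min⁻¹ to 2.53 min⁻¹, a fall of 9.52%, less than the 13.2% that one reading's scatter puts on the amber figure.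
- That step is 63.5 times the bite, so I scaled the fall down and reckoned 0.150% on the factor, less than the scatter on T, though this yardstick was read at more reagent than the flask holds.
- I therefore committed to 2 and 5.00, with 0.00576 M min⁻¹ for this flask.
- The forecast gave 2 and 5, saying “rate is proportional to catalyst”.
- The simulation gave 2.00 and 5.03.

    catalyst intermediate C ⇌ catalyst intermediate D (K = 0.370, k = 31.0 min⁻¹)
    reagent + catalyst intermediate B ⇌ idle complex, settled at all times (K = 13.0 M⁻¹)
    reagent + free catalyst → catalyst intermediate A (k = 54.0 M⁻¹ min⁻¹)
    catalyst intermediate D → free catalyst + product (k = 7000 min⁻¹)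
    catalyst intermediate A → by-product + catalyst intermediate B (k = 110 min⁻¹)
    starting material + catalyst intermediate B → catalyst intermediate C (k = 88.0 M⁻¹ min⁻¹)

- At 12.8 min the flask made product at 0.00618 M min⁻¹, and at 10.0 min the idle complex, off the working round, held 69.7% of the catalyst charged. Per catalyst, that rate is 3.86 min⁻¹ against T of 3.60 min⁻¹. For the flask at 1 mol%, T gives 0.0288 M min⁻¹, and the simulation's rate there was 0.0311 M min⁻¹.

(The data were computed for substances that don't exist.)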